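The cyclopentane core (C1 CH2O-acyl, C2 CH3, C3 O-acyl, C4 H2, C5 diol arm) and both acyl groups hide the same three-armed unit, so one organocatalytic malonate–dienal Michael adduct feeds both branches. In the core branch the ring is closed by forming C2–C3: a SmI2 ketyl–olefin 5-exo cyclisation of an acyclic aldehyde carrying an α-vinyl ester. It exploits the all-trans C1/C2/C3/C5 array: the single C5 stereocentre sets C2 and C3 through a chair transition state, and the epimeric C1 ester then converges by equilibration. The precursor is an open-chain aldehyde triester; reduction and acetonide formation release exactly the two hydroxyls that are acylated.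

Key step: step 5

Remarks on the chemistry (assumptions):
- Compound 1 is taken as the Z isomer. Any E isomer is harmless in the core branch (the alkene becomes a vinyl group) and in the acyl branch leads to the less stable enal isomer, which can be removed or equilibrated at compound 17.
- The sense of induction in step 2 is assigned from the usual face-shielding model of diarylprolinol silyl ether iminium ions.
- The descriptor at the branching carbon changes from S (6, 7) to R (8 onward) only through CIP priorities; the spatial arrangement is unchanged.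

Step 1
Reactants: 1 methyl (2Z)-2-bromobut-2-enoate; 2 2-[(1E)-3,3-diethoxyprop-1-en-1-yl]-4,4,5,5-tetramethyl-1,3,2-dioxaborolane
Product: 4 methyl (2E,3E)-2-ethylidene-5-oxopent-3-enoate, via diethyl acetal 3 (not isolated)
Conditions: Pd(dppf)Cl2 (divalent palladium precatalyst, 3 mol %), K3PO4, dioxane/H2O, 60 °C; then Amberlyst 15, acetone/H2O, rt
Reagents that add atoms: water, O
Why: Suzuki–Miyaura coupling of an alkenyl bromide with an alkenyl boronate proceeds with retention at both alkenes, and mild acid hydrolysis of the diethyl acetal should then release the dienal.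

Step 2
Reactants: 4 methyl (2E,3E)-2-ethylidene-5-oxopent-3-enoate; 5 dimethyl malonate
Product: 6 dimethyl 2-[(3S,4E)-4-(methoxycarbonyl)-1-oxohex-4-en-3-yl]propanedioate
Conditions: (R)-2-{bis[3,5-bis(trifluoromethyl)phenyl](trimethylsilyloxy)methyl}pyrrolidine (10 mol %), EtOH, 0 °C
Reagents that add atoms: none
Why: Iminium-catalysed Michael addition of a malonate to an enal, in which the diarylsilyloxymethyl group of the R catalyst shields one face of the E iminium ion so that the malonate should add to the β-carbon from the open face and set the S centre, the δ-carbon being hindered by its methyl group.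

Step 3
Reactants: 6 dimethyl 2-[(3S,4E)-4-(methoxycarbonyl)-1-oxohex-4-en-3-yl]propanedioate
Product: 7 dimethyl 2-[(3S,4E)-1,1-dimethoxy-4-(methoxycarbonyl)hex-4-en-3-yl]propanedioate
Conditions: HC(OMe)3, PPTS (cat.), MeOH, rt
Reagents that add atoms: trimethyl orthoformate, COC(OC)OC
Why: Acid-catalysed acetalisation with an orthoformate as water scavenger masks the aldehyde for the basic and reducing steps of both branches without touching the esters or the stereocentre.

Step 4
Reactants: 7 dimethyl 2-[(3S,4E)-1,1-dimethoxy-4-(methoxycarbonyl)hex-4-en-3-yl]propanedioate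
Product: 9 dimethyl 2-[(3R)-4-(methoxycarbonyl)-1-oxohex-5-en-3-yl]propanedioate (both C4 epimers), via vinyl acetal 8 (not isolated)
Conditions: LDA (LiN(i-Pr)2, 2.3 equiv), DMPU, THF, −78 °C; AcOH, −78 °C; then 2 M aq. HCl, rt
Reagents that add atoms: water, O
Why: Deconjugative protonation, in which the malonate is deprotonated first (which also blocks its loss by retro-Michael), γ-deprotonation of the 2-butenoate gives the extended enolate, kinetic α-protonation gives the β,γ-unsaturated ester and aqueous acid then hydrolyses the acetal; the configuration of the new α-centre does not matter because step 6 corrects it.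

Step 5
Reactants: 9 dimethyl 2-[(3R)-4-(methoxycarbonyl)-1-oxohex-5-en-3-yl]propanedioate (both C4 epimers)
Product: 10 methyl (2R,3R,5R)-5-(1,3-dimethoxy-1,3-dioxopropan-2-yl)-3-hydroxy-2-methylcyclopentane-1-carboxylate (both C1 epimers)
Conditions: SmI2 (divalent samarium, 2.5 equiv), HMPA (10 equiv), t-BuOH (2 equiv), THF, −78 → 0 °C, slow addition of 9
Reagents that add atoms: none
Why: SmI2 reduces the aldehyde (far more readily than the esters) to a samarium ketyl radical, which adds 5-exo-trig to the vinyl group to form the C2–C3 bond; the primary radical is reduced by a second SmI2 and the alkylsamarium is protonated by t-BuOH to give the C2 methyl group. The closest known reaction type is the SmI2/HMPA ketyl–olefin reductive cyclisation of δ,ε-unsaturated carbonyl compounds to trans-2-methylcyclopentanols. The only ring closed is the cyclopentane, by a 5-exo-trig radical closure through a chair-like transition state. C3 (carbinol) and C2 (methyl) are controlled by the existing C5 stereocentre: its bulky malonyl arm sits pseudo-equatorial, which places the C2 methyl cis to it, while the HMPA-solvated O–Sm group stays anti to the alkene, which puts OH trans to CH3. The step needs cyclisation to outrun pinacol coupling and simple aldehyde reduction, which slow addition at high dilution and HMPA should secure, and it needs the same facial outcome from both C1 epimers, which the larger conformational demand of the malonyl arm over the ester should secure.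

Step 6
Reactants: 10 methyl (2R,3R,5R)-5-(1,3-dimethoxy-1,3-dioxopropan-2-yl)-3-hydroxy-2-methylcyclopentane-1-carboxylate (both C1 epimers)
Product: 11 methyl (1S,2R,3R,5R)-5-(1,3-dimethoxy-1,3-dioxopropan-2-yl)-3-hydroxy-2-methylcyclopentane-1-carboxylate
Conditions: NaOMe (2 equiv), MeOH, 50 °C; then AcOH
Reagents that add atoms: none
Why: Base-mediated epimerisation of the only enolisable ring centre should funnel both epimers to the all-trans ester, in which the carboxylate avoids the cis-flanking methyl and malonyl groups, while the malonate is held as its enolate and so cannot leave by retro-Michael.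

Step 7
Reactants: 11 methyl (1S,2R,3R,5R)-5-(1,3-dimethoxy-1,3-dioxopropan-2-yl)-3-hydroxy-2-methylcyclopentane-1-carboxylate
Product: 12 2-[(1R,2S,3R,4R)-4-hydroxy-2-(hydroxymethyl)-3-methylcyclopentyl]propane-1,3-diol
Conditions: LiAlH4 (excess), THF, 0 → 50 °C; then H2O, aq. NaOH
Reagents that add atoms: none
Why: Hydride reduction of the three methyl esters with LiAlH4 should give the tetraol without touching any stereocentre.

Step 8
Reactants: 12 2-[(1R,2S,3R,4R)-4-hydroxy-2-(hydroxymethyl)-3-methylcyclopentyl]propane-1,3-diol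
Product: 13 (1R,2R,3S,4R)-4-(2,2-dimethyl-1,3-dioxan-5-yl)-3-(hydroxymethyl)-2-methylcyclopentan-1-ol
Conditions: Me2C(OMe)2 (1.2 equiv), PPTS (cat.), DMF, rt; then MeOH
Reagents that add atoms: 2,2-dimethoxypropane, COC(C)(C)OC
Why: Acetonide formation by transketalisation is selective for the 1,3-diol, the only pair of hydroxyls that can close a six-membered dioxane, and so leaves free exactly the C1 hydroxymethyl and C3 hydroxyl groups.

Step 9
Reactants: 7 dimethyl 2-[(3S,4E)-1,1-dimethoxy-4-(methoxycarbonyl)hex-4-en-3-yl]propanedioate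
Product: 15 (3S,4E)-3-(2,2-dimethoxyethyl)-4-(methoxycarbonyl)hex-4-enoic acid, via malonic acid 14 (not isolated)
Conditions: LiOH·H2O (2.1 equiv), THF/H2O, 0 °C → rt; AcOH to pH 5; then DMSO, 110 °C
Reagents that add atoms: lithium hydroxide, [Li+].[OH-]
Why: Saponification is selective for the unhindered malonate esters over the α-branched conjugated ester, and the hydrogen malonate then loses CO2 thermally (malonic acid decarboxylation) in a buffered medium that spares the acetal.

Step 10
Reactants: 15 (3S,4E)-3-(2,2-dimethoxyethyl)-4-(methoxycarbonyl)hex-4-enoic acid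
Product: 16 (3S,4E)-3-(2,2-dimethoxyethyl)-4-(hydroxymethyl)hex-4-enoic acid
Conditions: DIBAL-H (i-Bu2AlH, 4 equiv), CH2Cl2, −78 → −40 °C; Rochelle salt, pH 5 buffer
Reagents that add atoms: none
Why: DIBAL-H 1,2-reduction of the conjugated ester to the allylic alcohol, with the acid protected in situ as its unreactive aluminium carboxylate.

Step 11
Reactants: 16 (3S,4E)-3-(2,2-dimethoxyethyl)-4-(hydroxymethyl)hex-4-enoic acid
Product: 17 (3S,4E)-3-(2,2-dimethoxyethyl)-4-formylhex-4-enoic acid
Conditions: MnO2 (tetravalent manganese, excess), CH2Cl2, rt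
Reagents that add atoms: none
Why: Allylic oxidation with MnO2 is selective for the allylic alcohol and should give the E enal, which is also the thermodynamically favoured geometry.

Step 12
Reactants: 13 (1R,2R,3S,4R)-4-(2,2-dimethyl-1,3-dioxan-5-yl)-3-(hydroxymethyl)-2-methylcyclopentan-1-ol; 17 (3S,4E)-3-(2,2-dimethoxyethyl)-4-formylhex-4-enoic acid (2.5 equiv)
Product: 18 {(1S,2R,3R,5R)-5-(2,2-dimethyl-1,3-dioxan-5-yl)-3-{[(3S,4E)-3-(2,2-dimethoxyethyl)-4-formylhex-4-enoyl]oxy}-2-methylcyclopentyl}methyl (3S,4E)-3-(2,2-dimethoxyethyl)-4-formylhex-4-enoate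
Conditions: EDC·HCl (3 equiv), DMAP (0.5 equiv), CH2Cl2, 0 °C → rt
Reagents that add atoms: none
Why: Steglich esterification (carbodiimide with DMAP) should acylate both the primary and the secondary hydroxyl with an excess of the acid, no stereocentre being involved.

Step 13
Reactants: 18 the bis-ester bis-acetal acetonide
Product: 19 {(1S,2R,3R,5R)-5-(1,3-dihydroxypropan-2-yl)-3-{[(3S,4E)-4-formyl-3-(2-oxoethyl)hex-4-enoyl]oxy}-2-methylcyclopentyl}methyl (3S,4E)-4-formyl-3-(2-oxoethyl)hex-4-enoate (target)
Conditions: AcOH/THF/H2O (3:1:1), 40 °C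
Reagents that add atoms: water, O
Why: Acetal hydrolysis in aqueous acetic acid should cleave the two dimethyl acetals and the dioxane acetonide while the esters, the enals and all stereocentres survive.

Compound list
1 | methyl (2Z)-2-bromobut-2-enoate | C/C=C(\Br)C(=O)OC | starting material
2 | 2-[(1E)-3,3-diethoxyprop-1-en-1-yl]-4,4,5,5-tetramethyl-1,3,2-dioxaborolane | CCOC(OCC)/C=C/B1OC(C)(C)C(C)(C)O1 | starting material
3 | methyl (2E,3E)-5,5-diethoxy-2-ethylidenepent-3-enoate | CCOC(OCC)/C=C/C(=C\C)C(=O)OC | intermediate (not isolated)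
4 | methyl (2E,3E)-2-ethylidene-5-oxopent-3-enoate | O=C/C=C/C(=C\C)C(=O)OC | intermediate
5 | dimethyl malonate | COC(=O)CC(=O)OC | starting material
6 | dimethyl 2-[(3S,4E)-4-(methoxycarbonyl)-1-oxohex-4-en-3-yl]propanedioate | O=CC[C@H](/C(C(=O)OC)=C\C)C(C(=O)OC)C(=O)OC | intermediate
7 | dimethyl 2-[(3S,4E)-1,1-dimethoxy-4-(methoxycarbonyl)hex-4-en-3-yl]propanedioate | COC(OC)C[C@H](/C(C(=O)OC)=C\C)C(C(=O)OC)C(=O)OC | intermediate
8 | dimethyl 2-[(3R)-1,1-dimethoxy-4-(methoxycarbonyl)hex-5-en-3-yl]propanedioate (C4 epimers) | COC(OC)C[C@H](C(C=C)C(=O)OC)C(C(=O)OC)C(=O)OC | intermediate (not isolated)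
9 | dimethyl 2-[(3R)-4-(methoxycarbonyl)-1-oxohex-5-en-3-yl]propanedioate (C4 epimers) | O=CC[C@H](C(C=C)C(=O)OC)C(C(=O)OC)C(=O)OC | intermediate
10 | methyl (2R,3R,5R)-5-(1,3-dimethoxy-1,3-dioxopropan-2-yl)-3-hydroxy-2-methylcyclopentane-1-carboxylate (C1 epimers) | COC(=O)C1[C@@H](C)[C@H](O)C[C@H]1C(C(=O)OC)C(=O)OC | intermediate
11 | methyl (1S,2R,3R,5R)-5-(1,3-dimethoxy-1,3-dioxopropan-2-yl)-3-hydroxy-2-methylcyclopentane-1-carboxylate | COC(=O)[C@@H]1[C@@H](C)[C@H](O)C[C@H]1C(C(=O)OC)C(=O)OC | intermediate
12 | 2-[(1R,2S,3R,4R)-4-hydroxy-2-(hydroxymethyl)-3-methylcyclopentyl]propane-1,3-diol | OC[C@@H]1[C@@H](C)[C@H](O)C[C@H]1C(CO)CO | intermediate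
13 | (1R,2R,3S,4R)-4-(2,2-dimethyl-1,3-dioxan-5-yl)-3-(hydroxymethyl)-2-methylcyclopentan-1-ol | OC[C@@H]1[C@@H](C)[C@H](O)C[C@H]1C2COC(C)(C)OC2 | intermediate
14 | 2-[(3S,4E)-1,1-dimethoxy-4-(methoxycarbonyl)hex-4-en-3-yl]propanedioic acid | COC(OC)C[C@H](/C(C(=O)OC)=C\C)C(C(=O)O)C(=O)O | intermediate (not isolated)
15 | (3S,4E)-3-(2,2-dimethoxyethyl)-4-(methoxycarbonyl)hex-4-enoic acid | COC(OC)C[C@H](/C(C(=O)OC)=C\C)CC(=O)O | intermediate
16 | (3S,4E)-3-(2,2-dimethoxyethyl)-4-(hydroxymethyl)hex-4-enoic acid | COC(OC)C[C@H](/C(CO)=C\C)CC(=O)O | intermediate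
17 | (3S,4E)-3-(2,2-dimethoxyethyl)-4-formylhex-4-enoic acid | COC(OC)C[C@H](/C(C=O)=C\C)CC(=O)O | intermediate
18 | {(1S,2R,3R,5R)-5-(2,2-dimethyl-1,3-dioxan-5-yl)-3-{[(3S,4E)-3-(2,2-dimethoxyethyl)-4-formylhex-4-enoyl]oxy}-2-methylcyclopentyl}methyl (3S,4E)-3-(2,2-dimethoxyethyl)-4-formylhex-4-enoate | C/C=C(/C=O)[C@@H](CC(OC)OC)CC(=O)OC[C@@H]1[C@@H](C)[C@H](OC(=O)C[C@H](CC(OC)OC)/C(C=O)=C\C)C[C@H]1C2COC(C)(C)OC2 | intermediate
19 | {(1S,2R,3R,5R)-5-(1,3-dihydroxypropan-2-yl)-3-{[(3S,4E)-4-formyl-3-(2-oxoethyl)hex-4-enoyl]oxy}-2-methylcyclopentyl}methyl (3S,4E)-4-formyl-3-(2-oxoethyl)hex-4-enoate | C/C=C(/C=O)[C@@H](CC=O)CC(=O)OC[C@@H]1[C@@H](C)[C@H](OC(=O)C[C@H](CC=O)/C(C=O)=C\C)C[C@H]1C(CO)CO | target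

Total step count: 13. Longest linear sequence: 10 steps (steps 1–8, 12 and 13); the acyl branch (steps 9–11) leaves the common intermediate 7.

Steps most likely to fail

Step 5. The ketyl may be reduced further or dimerise by pinacol coupling faster than it adds to the unactivated vinyl group, and facial control may be weak for the mismatched C1 epimer. The fallback sets out from 9 and forms the same C2–C3 bond through an acyl radical instead of a ketyl. Thiol-catalysed radical hydroacylation (tert-dodecanethiol, AIBN, chlorobenzene, 80 °C) should close the ring 5-exo to methyl 5-(1,3-dimethoxy-1,3-dioxopropan-2-yl)-2-methyl-3-oxocyclopentane-1-carboxylate F1 as a mixture at C1 and C2. NaOMe in MeOH then equilibrates both enolisable centres to the all-trans ketone methyl (1S,2R,5R)-5-(1,3-dimethoxy-1,3-dioxopropan-2-yl)-2-methyl-3-oxocyclopentane-1-carboxylate F2. NaBH4 in MeOH at −78 °C, which reduces 2-alkylcyclopentanones mainly to the trans alcohol, should give 11, where the route is rejoined; the minor C3 epimer would be separated and recycled by oxidation.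

Step 2. Addition at the δ-carbon (1,6-addition) or isomerisation of the dienal through its trienamine may compete, lowering regioselectivity and enantiomeric purity. The fallback sets out from 4 and sets the same centre by iridium-catalysed allylic alkylation. Luche reduction (NaBH4, CeCl3·7H2O, MeOH) gives methyl (2E,3E)-2-ethylidene-5-hydroxypent-3-enoate F3, and methyl chloroformate with pyridine gives methyl (2E,3E)-2-ethylidene-5-[(methoxycarbonyl)oxy]pent-3-enoate F4. Branched-selective allylic alkylation with dimethyl malonate ([Ir(cod)Cl]2, monovalent iridium, with the enantiomer of the BINOL-derived bis(1-phenylethyl)amine phosphoramidite ligand that delivers the 3S product, TBD, THF) should give dimethyl 2-[(3S,4E)-4-(methoxycarbonyl)hexa-1,4-dien-3-yl]propanedioate F5. Hydroboration of the terminal vinyl group with 9-BBN and oxidation with NaBO3 gives dimethyl 2-[(3S,4E)-1-hydroxy-4-(methoxycarbonyl)hex-4-en-3-yl]propanedioate F6, and Dess–Martin oxidation returns to the route at 6.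

Step 4. The amide base may add in conjugate fashion, γ-deprotonation of the E-configured ester may be incomplete, or protonation at the γ-carbon may return the conjugated ester. The fallback sets out from 7 and replaces the enolate chemistry by photochemical deconjugation: irradiation at 254 nm with catalytic 1,2-dimethylimidazole in MeCN (E/Z isomerisation, 1,5-hydrogen shift to the dienol, base-mediated ketonisation) should give 8 directly. Hydrolysis with 2 M aq. HCl then returns to the route at 9; no new compound is made.

Further compounds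
F1 | step 5 | methyl 5-(1,3-dimethoxy-1,3-dioxopropan-2-yl)-2-methyl-3-oxocyclopentane-1-carboxylate (5R; C1 and C2 epimers) | COC(=O)C1C(C)C(=O)C[C@H]1C(C(=O)OC)C(=O)OC
F2 | step 5 | methyl (1S,2R,5R)-5-(1,3-dimethoxy-1,3-dioxopropan-2-yl)-2-methyl-3-oxocyclopentane-1-carboxylate | COC(=O)[C@@H]1[C@@H](C)C(=O)C[C@H]1C(C(=O)OC)C(=O)OC
F3 | step 2 | methyl (2E,3E)-2-ethylidene-5-hydroxypent-3-enoate | OC/C=C/C(=C\C)C(=O)OC
F4 | step 2 | methyl (2E,3E)-2-ethylidene-5-[(methoxycarbonyl)oxy]pent-3-enoate | COC(=O)OC/C=C/C(=C\C)C(=O)OC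
F5 | step 2 | dimethyl 2-[(3S,4E)-4-(methoxycarbonyl)hexa-1,4-dien-3-yl]propanedioate | C=C[C@H](/C(C(=O)OC)=C\C)C(C(=O)OC)C(=O)OC
F6 | step 2 | dimethyl 2-[(3S,4E)-1-hydroxy-4-(methoxycarbonyl)hex-4-en-3-yl]propanedioate | OCC[C@H](/C(C(=O)OC)=C\C)C(C(=O)OC)C(=O)OC
F0 | step 4 | none | none
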